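**Retrosynthetic overview**

1. Last bond: the central C(sp2)–C(sp2) single bond of the polyene (Suzuki–Miyaura), joining a dienynyl iodide that carries the enyne ring with an alkenylboronate that carries the butenolide and the triol ring.
2. The Z-ylidenebutenolide (third ring formed) comes from a tandem Sonogashira/5-exo lactonisation of (E)-2,3-dibromoacrylic acid with an enyne; its remaining α-bromide is then replaced by the vinyl group of the triol ring (Stille).
3. Both six-membered rings come from one C11 alcohol, (R)-4-ethynyl-3,5,5-trimethylcyclohex-3-en-1-ol: used as such for the enyne end (Sonogashira), and after syn-epoxidation, trans-diaxial hydrolysis and hydrostannation for the triol end.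
4. That carbocycle (first ring formed) is built in one operation from two acyclic pieces, a 1-methoxy-3-silyloxy diene from acetylacetone and mesityl oxide, by a TiCl4-mediated [4+2] annulation that forms the bond from the ring CH2 to the gem-dimethyl carbon and the bond between the two carbons that become the ring alkene; it supplies all 11 carbons of each end group (22 of the 37 carbons).
5. Enabling feature: in the cyclohexene ring the oxygen-bearing carbon and the methyl-bearing alkene carbon are 1,3-related (a latent pentane-2,4-dione), while the gem-dimethyl carbon is β to the first alkyne carbon through the alkyne-bearing ring carbon (a latent mesityl oxide whose acetyl group becomes the alkyne); the same carbon pattern recurs in the triol ring.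

Key step: step 3

Remark: the structure is taken as drawn, i.e. (R) at the carbinol of the enyne ring and, in the triol ring, the tertiary hydroxyl next to the vinyl group cis and the other tertiary hydroxyl trans to the secondary hydroxyl; a ketoreductase of the required sense is assumed to be found in a commercial screening panel.

**Route**

Step 1
Reactants: 1 acetylacetone (pentane-2,4-dione)
Product: 2 (E)-4-methoxypent-3-en-2-one
Conditions: HC(OMe)3, TsOH (cat.), MeOH, 23 °C
Reagents that add atoms: trimethyl orthoformate, COC(OC)OC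
Why: Acid-catalysed enol ether formation (O-methylation of the enolised 1,3-diketone through its dimethyl ketal) should give the thermodynamically preferred E vinylogous ester; no stereocenter is formed.

Step 2
Reactants: 2 (E)-4-methoxypent-3-en-2-one
Product: 3 (E)-4-methoxy-2-(trimethylsilyloxy)penta-1,3-diene
Conditions: LiN(iPr)2, THF, −78 °C; Me3SiCl, −78 °C to 23 °C
Reagents that add atoms: chlorotrimethylsilane, C[Si](C)(C)Cl
Why: Kinetic α′-deprotonation of the vinylogous ester at the acetyl methyl group and O-silylation (silyl enol ether formation) should give the cross-conjugated 1-methoxy-3-silyloxy diene.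

Step 3
Reactants: 3 (E)-4-methoxy-2-(trimethylsilyloxy)penta-1,3-diene, 4 mesityl oxide (4-methylpent-3-en-2-one)
Product: 7 4-acetyl-3,5,5-trimethylcyclohex-2-en-1-one, via titanium enolate 5 (not isolated), via methoxy ketone 6 (not isolated)
Conditions: 4, TiCl4 (2.2 equiv), CH2Cl2, −78 °C; 3, −78 °C to −20 °C; then 1 M HCl, THF, 23 °C
Reagents that add atoms: none
Why: TiCl4 activates mesityl oxide for a Mukaiyama–Michael addition of the CH2 terminus of 3 to the dimethyl-substituted β-carbon (first bond, giving the quaternary carbon), Me3SiCl is released, and titanium enolate 5 then adds through its α-carbon to the methoxy-bearing carbon of the TiCl4-bound β-methoxy enone (second bond) before methanol is lost by E1cB elimination during the acidic work-up. The closest known reactions are TiCl4-mediated Mukaiyama–Michael additions of silyl enol ethers to mesityl oxide, cyclohexenone annulations of 1-alkoxy-3-silyloxy dienes with enones, and the Lewis-acid Diels–Alder reaction of mesityl oxide with penta-1,3-diene, which joins the same two pairs of ring atoms. The six-membered carbocycle is closed in a 6-(enolexo)-endo-trig Michael addition–elimination, so that the whole operation is a stepwise [4+2] annulation. The one stereocenter formed (the acetyl-bearing carbon of 7) arises racemic and needs no control, because step 4 turns it into an alkene carbon. The step needs regioselectivity in both bond formations: the CH2 terminus is the most nucleophilic site of the diene (β-carbon of the silyl enol ether, pushed further by the methoxy group), and as long as the acetyl group is masked as its enolate the methoxy-bearing carbon is the only electrophile within reach, which excludes the aldol closures open to a protonated triketone. Either position of the new ring double bond (conjugated with the ring ketone or with the acetyl group) is acceptable, since step 4 converges both.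

Step 4
Reactants: 7 4-acetyl-3,5,5-trimethylcyclohex-2-en-1-one
Product: 8 1-(7,9,9-trimethyl-1,4-dioxaspiro[4.5]dec-7-en-8-yl)ethan-1-one
Conditions: HOCH2CH2OH, TsOH (cat.), benzene, reflux, water separator
Reagents that add atoms: ethylene glycol, OCCO
Why: Acid-catalysed ketalisation of the unhindered ring ketone runs through the dienol and should move the double bond out of conjugation (deconjugative ketalisation, known for 3-oxocyclohexenes of this type) into the tetrasubstituted position conjugated with the acetyl group, which is too hindered to ketalise; the racemic stereocenter of 7 is erased.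

Step 5
Reactants: 8 1-(7,9,9-trimethyl-1,4-dioxaspiro[4.5]dec-7-en-8-yl)ethan-1-one
Product: 10 8-ethynyl-7,9,9-trimethyl-1,4-dioxaspiro[4.5]dec-7-ene, via enol phosphate 9 (not isolated)
Conditions: LiN(iPr)2 (1.1 equiv), THF, −78 °C; ClP(O)(OEt)2, −78 °C to 23 °C; LiN(iPr)2 (2.3 equiv), −78 °C to 23 °C; H2O
Reagents that add atoms: none
Why: Conversion of a methyl ketone into a terminal alkyne by kinetic enolisation at the methyl group, O-phosphorylation and base-induced β-elimination of diethyl phosphate from enol phosphate 9 (known for 1-acylcyclohexenes); the ketal is inert to base.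

Step 6
Reactants: 10 8-ethynyl-7,9,9-trimethyl-1,4-dioxaspiro[4.5]dec-7-ene
Product: 11 4-ethynyl-3,5,5-trimethylcyclohex-3-en-1-one
Conditions: 1 M HCl (aq), THF, 0 °C, short contact time
Reagents that add atoms: water, O
Why: Mild acid-catalysed ketal hydrolysis under kinetic control should free the ketone without moving the tetrasubstituted, alkyne-conjugated double bond into conjugation with it; the β,γ-unsaturated ketone is used at once.

Step 7
Reactants: 11 4-ethynyl-3,5,5-trimethylcyclohex-3-en-1-one
Product: 12 (R)-4-ethynyl-3,5,5-trimethylcyclohex-3-en-1-ol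
Conditions: ketoreductase (NADPH-dependent), NADP+ (cat.), iPrOH (10 vol%), KH2PO4/K2HPO4 buffer pH 7.0, 30 °C
Reagents that add atoms: none
Why: Enzymatic asymmetric ketone reduction by a ketoreductase (short-chain dehydrogenase class) should deliver hydride to one face of a ketone whose two CH2 flanks differ only one atom further out (CH2–C(CH3)2 against CH2–C(CH3)=), a distinction no small hydride reagent makes; the (R) centre is set by the enzyme, the closest precedent being the enzymatic reduction of 2,2,6-trimethylcyclohexane-1,4-dione at the corresponding carbonyl to the (4R)-alcohol, and the neutral buffer spares the β,γ-double bond.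

Step 8
Reactants: 12 (R)-4-ethynyl-3,5,5-trimethylcyclohex-3-en-1-ol
Product: 13 (1S,3S,6S)-6-ethynyl-1,5,5-trimethyl-7-oxabicyclo[4.1.0]heptan-3-ol (epoxide oxygen cis to the hydroxyl)
Conditions: mCPBA, NaHCO3, CH2Cl2, 0 °C
Reagents that add atoms: 3-chloroperoxybenzoic acid, O=C(OO)c1cccc(Cl)c1
Why: Hydroxyl-directed (Henbest-type) peracid epoxidation of the electron-rich tetrasubstituted ring alkene (the alkyne is inert) should deliver oxygen to the face of the free homoallylic hydroxyl, which with the hydroxyl equatorial is also the face away from the pseudoaxial methyl of the gem-dimethyl group, so both epoxide carbons are set cis to the secondary hydroxyl.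

Step 9
Reactants: 13 (1S,3S,6S)-6-ethynyl-1,5,5-trimethyl-7-oxabicyclo[4.1.0]heptan-3-ol
Product: 14 (1S,2R,4S)-1-ethynyl-2,6,6-trimethylcyclohexane-1,2,4-triol
Conditions: 0.5 M HClO4 (aq), THF, 0 °C to 23 °C
Reagents that add atoms: water, O
Why: Acid-catalysed epoxide hydrolysis should open the ring at the methyl-bearing carbon with inversion (trans-diaxial Fürst–Plattner opening with the secondary hydroxyl equatorial; the ethynyl-bearing carbon is inductively deactivated and neopentyl), which puts the new tertiary hydroxyl trans and leaves the ethynyl carbinol hydroxyl cis to the secondary hydroxyl, as in the target.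

Step 10
Reactants: 14 (1S,2R,4S)-1-ethynyl-2,6,6-trimethylcyclohexane-1,2,4-triol
Product: 15 (1R,2R,4S)-2,6,6-trimethyl-1-[(E)-2-(tributylstannyl)ethenyl]cyclohexane-1,2,4-triol
Conditions: Bu3SnH, PdCl2(PPh3)2 (cat.), THF, 0 °C to 23 °C
Reagents that add atoms: tributyltin hydride, CCCC[SnH](CCCC)CCCC
Why: Palladium-catalysed syn-hydrostannation of the terminal alkyne should place tin on the terminal carbon, because the quaternary carbinol blocks the internal position, and give the E-alkenylstannane; the free hydroxyls are tolerated.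

Step 11
Reactants: 16 propiolic acid
Product: 17 (E)-2,3-dibromoprop-2-enoic acid
Conditions: Br2, CHCl3, 0 °C to 23 °C, dark
Reagents that add atoms: bromine, BrBr
Why: Electrophilic anti-addition of bromine to the alkyne gives the E-dibromide, in which the β-bromine is cis to the carboxyl group as the later lactonisation requires.

Step 12
Reactants: 18 (E)-3-methylpent-2-en-4-yn-1-ol
Product: 19 (E)-3-methylpent-2-en-4-ynal
Conditions: MnO2, CH2Cl2, 23 °C
Reagents that add atoms: none
Why: Allylic oxidation of the primary allylic alcohol with MnO2 gives the enal without touching the alkyne or the E double bond.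

Step 13
Reactants: 19 (E)-3-methylpent-2-en-4-ynal
Product: 20 2-[(1E,3E)-4-methylhexa-1,3-dien-5-yn-1-yl]-4,4,5,5-tetramethyl-1,3,2-dioxaborolane
Conditions: Cl2CHB(pin), CrCl2, LiI, THF, 23 °C
Reagents that add atoms: 2-(dichloromethyl)-4,4,5,5-tetramethyl-1,3,2-dioxaborolane, ClC(Cl)B1OC(C)(C)C(C)(C)O1
Why: Takai–Utimoto boryl-olefination (geminal dichromium reagent) converts the aldehyde into the E-alkenyl pinacol boronate, the E geometry following from the anti-periplanar elimination of the β-oxidochromium intermediate; the terminal alkyne is tolerated.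

Step 14
Reactants: 17 (E)-2,3-dibromoprop-2-enoic acid, 20 2-[(1E,3E)-4-methylhexa-1,3-dien-5-yn-1-yl]-4,4,5,5-tetramethyl-1,3,2-dioxaborolane
Product: 22 (Z)-3-bromo-5-[(2E,4E)-2-methyl-5-(4,4,5,5-tetramethyl-1,3,2-dioxaborolan-2-yl)penta-2,4-dien-1-ylidene]furan-2(5H)-one, via enynoic acid 21 (not isolated)
Conditions: PdCl2(PPh3)2 (cat.), CuI (cat.), Et3N, MeCN, 23 °C
Reagents that add atoms: none
Why: Tandem Sonogashira coupling/5-exo-dig lactonisation: the β-bromine (cis to CO2H and more reactive than the α-bromine) couples with the terminal alkyne to give enynoic acid 21, whose carboxylate adds anti across the metal-activated alkyne to give the Z-ylidenebutenolide; the boronate is inert without aqueous base.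

Step 15
Reactants: 22 (Z)-3-bromo-5-[(2E,4E)-2-methyl-5-(4,4,5,5-tetramethyl-1,3,2-dioxaborolan-2-yl)penta-2,4-dien-1-ylidene]furan-2(5H)-one, 15 (1R,2R,4S)-2,6,6-trimethyl-1-[(E)-2-(tributylstannyl)ethenyl]cyclohexane-1,2,4-triol
Product: 23 (Z)-5-[(2E,4E)-2-methyl-5-(4,4,5,5-tetramethyl-1,3,2-dioxaborolan-2-yl)penta-2,4-dien-1-ylidene]-3-[(E)-2-((1R,2R,4S)-1,2,4-trihydroxy-2,6,6-trimethylcyclohexyl)ethenyl]furan-2(5H)-one
Conditions: Pd2(dba)3 (cat.), AsPh3, NMP, 23 °C, dark
Reagents that add atoms: none
Why: Stille coupling of the activated α-bromobutenolide with the E-alkenylstannane proceeds with retention at both alkenes under neutral conditions, so the free triol, the lactone and the boronate (which needs base to transmetalate) are left alone.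

Step 16
Reactants: 24 ethyl acetoacetate
Product: 25 ethyl (E)-3-(trifluoromethylsulfonyloxy)but-2-enoate
Conditions: Tf2O, aq. Me4NOH, hexane, 5 °C
Reagents that add atoms: trifluoromethanesulfonic anhydride, O=S(=O)(OS(=O)(=O)C(F)(F)F)C(F)(F)F
Why: O-triflation of the β-keto ester enolate with a non-chelating counter-ion should favour the E enol triflate (triflate trans to the ester), the geometry needed for the methyl-bearing alkene next to the alkyne (enol triflate formation).

Step 17
Reactants: 12 (R)-4-ethynyl-3,5,5-trimethylcyclohex-3-en-1-ol, 25 ethyl (E)-3-(trifluoromethylsulfonyloxy)but-2-enoate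
Product: 26 ethyl (E)-5-[(R)-4-hydroxy-2,6,6-trimethylcyclohex-1-en-1-yl]-3-methylpent-2-en-4-ynoate
Conditions: PdCl2(PPh3)2 (cat.), CuI (cat.), Et3N, THF, 23 °C
Reagents that add atoms: none
Why: Sonogashira coupling of the terminal alkyne with the enol triflate proceeds with retention of the E geometry and tolerates the free secondary hydroxyl.

Step 18
Reactants: 26 ethyl (E)-5-[(R)-4-hydroxy-2,6,6-trimethylcyclohex-1-en-1-yl]-3-methylpent-2-en-4-ynoate
Product: 27 (R)-4-[(E)-5-hydroxy-3-methylpent-3-en-1-yn-1-yl]-3,5,5-trimethylcyclohex-3-en-1-ol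
Conditions: iBu2AlH (3.5 equiv), CH2Cl2, −78 °C; aq. KNaC4H4O6
Reagents that add atoms: none
Why: 1,2-Reduction of the conjugated ester to the allylic alcohol with the aluminium hydride; the excess covers the free hydroxyl.

Step 19
Reactants: 27 (R)-4-[(E)-5-hydroxy-3-methylpent-3-en-1-yn-1-yl]-3,5,5-trimethylcyclohex-3-en-1-ol
Product: 28 (E)-5-[(R)-4-hydroxy-2,6,6-trimethylcyclohex-1-en-1-yl]-3-methylpent-2-en-4-ynal
Conditions: MnO2, CH2Cl2, 23 °C
Reagents that add atoms: none
Why: Chemoselective allylic oxidation with MnO2: the primary allylic alcohol is oxidised while the secondary homoallylic ring alcohol is not.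

Step 20
Reactants: 28 (E)-5-[(R)-4-hydroxy-2,6,6-trimethylcyclohex-1-en-1-yl]-3-methylpent-2-en-4-ynal
Product: 29 (R)-4-[(3E,5E)-6-iodo-3-methylhexa-3,5-dien-1-yn-1-yl]-3,5,5-trimethylcyclohex-3-en-1-ol
Conditions: CHI3, CrCl2, THF/1,4-dioxane, 0 °C to 23 °C
Reagents that add atoms: iodoform, IC(I)I
Why: Takai iodo-olefination homologates the enal to the E-alkenyl iodide; the E selectivity should be high in dioxane-rich solvent and any minor Z isomer should be separable at this small, stable stage.

Step 21
Reactants: 29 (R)-4-[(3E,5E)-6-iodo-3-methylhexa-3,5-dien-1-yn-1-yl]-3,5,5-trimethylcyclohex-3-en-1-ol, 23 (Z)-5-[(2E,4E)-2-methyl-5-(4,4,5,5-tetramethyl-1,3,2-dioxaborolan-2-yl)penta-2,4-dien-1-ylidene]-3-[(E)-2-((1R,2R,4S)-1,2,4-trihydroxy-2,6,6-trimethylcyclohexyl)ethenyl]furan-2(5H)-one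
Product: 30 CNP0163979.1, (Z)-5-[(2E,4E,6E,8E)-11-((R)-4-hydroxy-2,6,6-trimethylcyclohex-1-en-1-yl)-2,9-dimethylundeca-2,4,6,8-tetraen-10-yn-1-ylidene]-3-[(E)-2-((1R,2R,4S)-1,2,4-trihydroxy-2,6,6-trimethylcyclohexyl)ethenyl]furan-2(5H)-one
Conditions: Pd(PPh3)4 (cat.), TlOEt, THF/H2O (3:1), 23 °C, degassed, dark
Reagents that add atoms: none
Why: Suzuki–Miyaura coupling of the E-alkenyl iodide with the E-alkenylboronate joins the two halves with retention at both partners; TlOEt speeds transmetalation at room temperature so that the polyene, the ylidenebutenolide and the four free hydroxyls should survive, and no protecting group has to be removed afterwards.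

**Compound list**

1 | acetylacetone (pentane-2,4-dione) | CC(=O)CC(C)=O | starting material
2 | (E)-4-methoxypent-3-en-2-one | CC(=O)/C=C(\C)OC | intermediate
3 | (E)-4-methoxy-2-(trimethylsilyloxy)penta-1,3-diene | C=C(O[Si](C)(C)C)/C=C(\C)OC | intermediate
4 | mesityl oxide (4-methylpent-3-en-2-one) | CC(=O)C=C(C)C | starting material
5 | trichlorotitanium enolate of (E)-8-methoxy-4,4-dimethylnon-7-ene-2,6-dione (enolate at C2=C3) | CC(O[Ti](Cl)(Cl)Cl)=CC(C)(C)CC(=O)/C=C(\C)OC | intermediate (not isolated)
6 | 4-acetyl-3-methoxy-3,5,5-trimethylcyclohexan-1-one (present as its titanium complex) | CC(=O)C1C(C)(C)CC(=O)CC1(C)OC | intermediate (not isolated)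
7 | 4-acetyl-3,5,5-trimethylcyclohex-2-en-1-one (racemic) | CC(=O)C1C(C)=CC(=O)CC1(C)C | intermediate
8 | 1-(7,9,9-trimethyl-1,4-dioxaspiro[4.5]dec-7-en-8-yl)ethan-1-one | CC(=O)C1=C(C)CC2(CC1(C)C)OCCO2 | intermediate
9 | diethyl 1-(7,9,9-trimethyl-1,4-dioxaspiro[4.5]dec-7-en-8-yl)ethenyl phosphate | C=C(OP(=O)(OCC)OCC)C1=C(C)CC2(CC1(C)C)OCCO2 | intermediate (not isolated)
10 | 8-ethynyl-7,9,9-trimethyl-1,4-dioxaspiro[4.5]dec-7-ene | C#CC1=C(C)CC2(CC1(C)C)OCCO2 | intermediate
11 | 4-ethynyl-3,5,5-trimethylcyclohex-3-en-1-one | C#CC1=C(C)CC(=O)CC1(C)C | intermediate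
12 | (R)-4-ethynyl-3,5,5-trimethylcyclohex-3-en-1-ol | CC1=C(C#C)C(C)(C)C[C@H](O)C1 | intermediate
13 | (1S,3S,6S)-6-ethynyl-1,5,5-trimethyl-7-oxabicyclo[4.1.0]heptan-3-ol | C#C[C@@]12C(C)(C)C[C@H](O)C[C@]1(C)O2 | intermediate
14 | (1S,2R,4S)-1-ethynyl-2,6,6-trimethylcyclohexane-1,2,4-triol | C#C[C@@]1(O)C(C)(C)C[C@H](O)C[C@@]1(C)O | intermediate
15 | (1R,2R,4S)-2,6,6-trimethyl-1-[(E)-2-(tributylstannyl)ethenyl]cyclohexane-1,2,4-triol | CCCC[Sn](CCCC)(CCCC)/C=C/[C@@]1(O)C(C)(C)C[C@H](O)C[C@@]1(C)O | intermediate
16 | propiolic acid | C#CC(=O)O | starting material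
17 | (E)-2,3-dibromoprop-2-enoic acid | OC(=O)/C(Br)=C\Br | intermediate
18 | (E)-3-methylpent-2-en-4-yn-1-ol | C#C/C(C)=C/CO | starting material
19 | (E)-3-methylpent-2-en-4-ynal | C#C/C(C)=C/C=O | intermediate
20 | 2-[(1E,3E)-4-methylhexa-1,3-dien-5-yn-1-yl]-4,4,5,5-tetramethyl-1,3,2-dioxaborolane | C#C/C(C)=C/C=C/B1OC(C)(C)C(C)(C)O1 | intermediate
21 | (2E,6E,8E)-2-bromo-6-methyl-9-(4,4,5,5-tetramethyl-1,3,2-dioxaborolan-2-yl)nona-2,6,8-trien-4-ynoic acid | OC(=O)/C(Br)=C\C#C/C(C)=C/C=C/B1OC(C)(C)C(C)(C)O1 | intermediate (not isolated)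
22 | (Z)-3-bromo-5-[(2E,4E)-2-methyl-5-(4,4,5,5-tetramethyl-1,3,2-dioxaborolan-2-yl)penta-2,4-dien-1-ylidene]furan-2(5H)-one | CC1(C)OB(/C=C/C=C(C)/C=C2C=C(Br)C(=O)O/2)OC1(C)C | intermediate
23 | (Z)-5-[(2E,4E)-2-methyl-5-(4,4,5,5-tetramethyl-1,3,2-dioxaborolan-2-yl)penta-2,4-dien-1-ylidene]-3-[(E)-2-((1R,2R,4S)-1,2,4-trihydroxy-2,6,6-trimethylcyclohexyl)ethenyl]furan-2(5H)-one | CC1(C)OB(/C=C/C=C(C)/C=C2C=C(/C=C/[C@@]3(O)C(C)(C)C[C@H](O)C[C@@]3(C)O)C(=O)O/2)OC1(C)C | intermediate
24 | ethyl acetoacetate | CCOC(=O)CC(C)=O | starting material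
25 | ethyl (E)-3-(trifluoromethylsulfonyloxy)but-2-enoate | CCOC(=O)/C=C(\C)OS(=O)(=O)C(F)(F)F | intermediate
26 | ethyl (E)-5-[(R)-4-hydroxy-2,6,6-trimethylcyclohex-1-en-1-yl]-3-methylpent-2-en-4-ynoate | CC1=C(C#C/C(C)=C/C(=O)OCC)C(C)(C)C[C@H](O)C1 | intermediate
27 | (R)-4-[(E)-5-hydroxy-3-methylpent-3-en-1-yn-1-yl]-3,5,5-trimethylcyclohex-3-en-1-ol | CC1=C(C#C/C(C)=C/CO)C(C)(C)C[C@H](O)C1 | intermediate
28 | (E)-5-[(R)-4-hydroxy-2,6,6-trimethylcyclohex-1-en-1-yl]-3-methylpent-2-en-4-ynal | CC1=C(C#C/C(C)=C/C=O)C(C)(C)C[C@H](O)C1 | intermediate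
29 | (R)-4-[(3E,5E)-6-iodo-3-methylhexa-3,5-dien-1-yn-1-yl]-3,5,5-trimethylcyclohex-3-en-1-ol | CC1=C(C#C/C(C)=C/C=C/I)C(C)(C)C[C@H](O)C1 | intermediate
30 | CNP0163979.1 | CC1=C(C#C/C(C)=C/C=C/C=C/C=C(C)/C=C2C=C(/C=C/[C@@]3(O)C(C)(C)C[C@H](O)C[C@@]3(C)O)C(=O)O/2)C(C)(C)C[C@H](O)C1 | target

**Summary**

Total step count: 21.
Longest linear sequence: 12 steps (steps 1–7, 8–10, 15, 21; the arm through steps 1–7, 17–20, 21 is equally long).

Steps most likely to fail:

Step 3. The ring closure of the titanium enolate onto the hindered methoxy-bearing carbon may stall, or TiCl4 may strip the silyl group from the diene before it adds, so that only open-chain material forms. Fallback: a Robinson-type annulation, setting out from mesityl oxide 4 and ethyl acetoacetate 24. Condensation with ZnCl2 in refluxing toluene/heptane with removal of water should give ethyl 2,6,6-trimethyl-4-oxocyclohex-2-ene-1-carboxylate F1. Deconjugative ketalisation (ethylene glycol, TsOH) should give ethyl 7,9,9-trimethyl-1,4-dioxaspiro[4.5]dec-7-ene-8-carboxylate F2. LiAlH4 reduction should give (7,9,9-trimethyl-1,4-dioxaspiro[4.5]dec-7-en-8-yl)methanol F3, and MnO2 oxidation 7,9,9-trimethyl-1,4-dioxaspiro[4.5]dec-7-ene-8-carbaldehyde F4. Ohira–Bestmann homologation (dimethyl (1-diazo-2-oxopropyl)phosphonate, K2CO3, MeOH) then leads to alkyne ketal 10, where the route resumes.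

Step 7. The enzyme may not tell the two CH2 flanks apart well enough, or the ring double bond may drift into conjugation with the ketone in the buffer before reduction. Fallback: resolution in place of asymmetric reduction, setting out from ketone 11. NaBH4/CeCl3 (MeOH, −40 °C) should give racemic 4-ethynyl-3,5,5-trimethylcyclohex-3-en-1-ol F5. Lipase-catalysed acylation (Burkholderia cepacia lipase, vinyl acetate, MTBE) should acetylate the (R)-alcohol faster, the CH2C(CH3)2 flank being the large group, to give (R)-4-ethynyl-3,5,5-trimethylcyclohex-3-en-1-yl acetate F6, which is separated from the unreacted (S)-alcohol. Methanolysis (K2CO3, MeOH) returns to 12; the (S)-alcohol can be oxidised back to 11.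

Step 21. Protodeboronation of the electron-poor trienylboronate, or base-induced opening or isomerisation of the ylidenebutenolide, may outrun the cross-coupling. Fallback: change the order of bond construction so that the Suzuki coupling is done before the lactone exists, setting out from iodide 29 and the small boronate 20. Their Suzuki–Miyaura coupling (Pd(PPh3)4, TlOEt) should give (R)-4-[(3E,5E,7E,9E)-3,10-dimethyldodeca-3,5,7,9-tetraene-1,11-diyn-1-yl]-3,5,5-trimethylcyclohex-3-en-1-ol F7. Tandem Sonogashira/lactonisation of its terminal alkyne with acid 17 (PdCl2(PPh3)2, CuI, Et3N) should give (Z)-3-bromo-5-[(2E,4E,6E,8E)-11-((R)-4-hydroxy-2,6,6-trimethylcyclohex-1-en-1-yl)-2,9-dimethylundeca-2,4,6,8-tetraen-10-yn-1-ylidene]furan-2(5H)-one F8. A base-free Stille coupling with stannane 15 (Pd2(dba)3, AsPh3) then gives target 30.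

Further compounds
F1 | step 3 | ethyl 2,6,6-trimethyl-4-oxocyclohex-2-ene-1-carboxylate | CCOC(=O)C1C(C)=CC(=O)CC1(C)C
F2 | step 3 | ethyl 7,9,9-trimethyl-1,4-dioxaspiro[4.5]dec-7-ene-8-carboxylate | CCOC(=O)C1=C(C)CC2(CC1(C)C)OCCO2
F3 | step 3 | (7,9,9-trimethyl-1,4-dioxaspiro[4.5]dec-7-en-8-yl)methanol | OCC1=C(C)CC2(CC1(C)C)OCCO2
F4 | step 3 | 7,9,9-trimethyl-1,4-dioxaspiro[4.5]dec-7-ene-8-carbaldehyde | O=CC1=C(C)CC2(CC1(C)C)OCCO2
F5 | step 7 | racemic 4-ethynyl-3,5,5-trimethylcyclohex-3-en-1-ol | C#CC1=C(C)CC(O)CC1(C)C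
F6 | step 7 | (R)-4-ethynyl-3,5,5-trimethylcyclohex-3-en-1-yl acetate | CC1=C(C#C)C(C)(C)C[C@H](OC(C)=O)C1
F7 | step 21 | (R)-4-[(3E,5E,7E,9E)-3,10-dimethyldodeca-3,5,7,9-tetraene-1,11-diyn-1-yl]-3,5,5-trimethylcyclohex-3-en-1-ol | CC1=C(C#C/C(C)=C/C=C/C=C/C=C(C)/C#C)C(C)(C)C[C@H](O)C1
F8 | step 21 | (Z)-3-bromo-5-[(2E,4E,6E,8E)-11-((R)-4-hydroxy-2,6,6-trimethylcyclohex-1-en-1-yl)-2,9-dimethylundeca-2,4,6,8-tetraen-10-yn-1-ylidene]furan-2(5H)-one | CC1=C(C#C/C(C)=C/C=C/C=C/C=C(C)/C=C2C=C(Br)C(=O)O/2)C(C)(C)C[C@H](O)C1
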